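The numbers were chosen freely; what happens was integrated by code.

Reckon this flask as a feed into a pool with a drain, beginning from what stands here.

    X ⇌ Z, rate k1*(csat - [Z]) (k1 = 0.57 s⁻¹, csat = 14 mM)
    E + Z → E.Z (k2 = 0.20 M⁻¹ s⁻¹)
    E → J (k3 = 0.0022 s⁻¹)
    E.Z ⇌ G (K4 = 0.34, k4 = 0.011 s⁻¹)
    E.Z → D (k5 = 0.013 s⁻¹)
    L ⇌ E.Z, rate k6*(cs6 - [E.Z]) while solid is left; crystals form when [E.Z] > cs6 (cs6 = 27 mM, k6 = 0.43 s⁻¹)

E 0.050 M; X 14 mM (held); time 1.5 min

1. how much E.Z and L together there is at 1.5 min, in percent of the E charged
2. the change that raises the amount of E.Z and L together at 1.5 min, in percent of the E charged most ("none" if none brings more than 2 percentage points) (zeta / epsilon / beta / gamma / none)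
3. amount of E.Z and L together at 1.5 min, in percent of the E charged, after epsilon

- zeta: doubling the solubility in step 6, all else as stated
- epsilon: doubling the transfer coefficient of step 1, all else as stated
- beta: doubling the dissolution coefficient of step 6, all else as stated
- gamma: doubling the saturation concentration of X, all else as stated

- for E.Z the L are counted in
- as a solid, counted per litre of solution: L
- at the start none of Z is dissolved
- run time (flask): 1.5 min

How does E enter E.Z? It enters through Z, and Z refills with a half-life of 1.22 s, far shorter than the 1.2 min in which the step to E.Z alone would halve it, so I replace the curve of [Z] by its plateau at saturation and get a pseudo-first-order feed of 0.168 min⁻¹, while with the step to J beside it E leaves at 0.300 min⁻¹.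

But does E.Z stay where it is made? It does not, yet E.Z and G relax in 0.266 min, short against the 1.5 min of the run, so I treat them as one pool in pre-equilibrium, of which 74.6% is dissolved E.Z, and the drain constant, the constant of the step to D times that dissolved share, is 0.582 min⁻¹.

What comes out? Feed and drain in series, times the dissolved share, give my 9.78%, which is 4.89 mM, less than the solubility of 27 mM, so I expect no L, and zeta and beta find nothing to act on, while epsilon, which doubles k1, speeds a refill that is already far faster than the use of Z, so I expect it to leave the plateau nearly where it is.

Doubling csat also empties E faster, so does gamma still pay? My reckoning gives 17.1%, a gain of 7.3 percentage points, more than the 2 points asked, so I commit to gamma.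

The forecast says 9.7%, 9.8% after epsilon, and gamma, holding that “doubling the saturation concentration nearly doubles the Z available and the formation rate”; my figure for y stands a little above its figure.

This flask gives 9.66%, 9.77% after epsilon, and gamma as the best change, with a gain of 7.2 points, so the forecast stands; the reading time would have to go to 0.410 min or 7.01 min before y moved by 5 points.

This flask is not at rest at 1.50 min: 64.3% of the E is still unbound, and at that moment dissolved E.Z is made 1.21 times faster than it is used up, going into its other forms counted as use. Feed and drain carried to 15.0 min give 0.487%, and the run gives 0.510%, with E down to 1.13%, J at 43.9% and D at 54.2%.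

For the neighbour left until 6.0 min, the same feed and drain give 5.99%, and that flask gives 5.92%.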